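The cycloheptane is cut into an oxyallyl unit C5–C6–C7 (oxygen on C6) and a 2-siloxydiene C8–C9–C10–C1 (oxygen on C9), already linked through C2–C4. Core numbering: C1 is the methyl-bearing fusion carbon, C2–C4 follow (C4 is the isopropyl carbinol), C5 is the fusion CH, and C6–C10 run round the seven-membered ring. One cationic (4+3) cycloaddition forms C1–C5 and C7–C8, closes the five- and the seven-membered ring, sets quaternary C1 under control of C4 and leaves both ring oxygens in place. Its precursor is an open-chain chloromethyl ketone with the C4 tertiary silyl ether (from a Sharpless epoxidation) and an (E,Z)-silyl dienol ether; the chloride is introduced last.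

Key step: step 12

Remark: bicyclic compounds are described with the core numbering; β is the face of the C1 methyl, α the opposite face, and Δ9(10) means a C9=C10 double bond.
Remark: C4 is (S) in the open-chain compounds and (R) in the bicycles. The spatial arrangement is the same; ring closure changes the CIP ranking of C5 against isopropyl.
Assumption: 1, 3 and 20 are bought.

Step 1
Reactants: 1 ethyl 4-methyl-3-oxopentanoate
Product: 2 ethyl (2Z)-4-methyl-3-[(trifluoromethylsulfonyl)oxy]pent-2-enoate
Conditions: Tf2O, sat. aq. LiOH, hexanes, 5 °C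
Reagents that add atoms: trifluoromethanesulfonic anhydride, O=S(=O)(OS(=O)(=O)C(F)(F)F)C(F)(F)F
Why: O-triflation of the chelated lithium enolate of the β-keto ester should fix the enol triflate as the Z isomer (OTf cis to the ester); no stereocentre is formed.

Step 2
Reactants: 2 ethyl (2Z)-4-methyl-3-[(trifluoromethylsulfonyl)oxy]pent-2-enoate; 3 (4-bromobut-1-yn-1-yl)trimethylsilane
Product: 5 ethyl (2E)-3-isopropyl-7-(trimethylsilyl)hept-2-en-6-ynoate, via Grignard reagent 4 (not isolated)
Conditions: 3, Mg, THF; then 2, Fe(acac)3 (5 mol %), THF/NMP, −30 °C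
Reagents that add atoms: none
Why: Iron-catalysed Kumada-type coupling of an alkyl Grignard reagent with an enol triflate outruns addition to the ester and goes with retention, so the new chain ends cis to the ester and isopropyl trans.

Step 3
Reactants: 5 ethyl (2E)-3-isopropyl-7-(trimethylsilyl)hept-2-en-6-ynoate
Product: 6 (2E)-3-isopropyl-7-(trimethylsilyl)hept-2-en-6-yn-1-ol
Conditions: iBu2AlH (2.2 equiv), CH2Cl2, −78 °C
Reagents that add atoms: none
Why: 1,2-Reduction of the conjugated ester by the aluminium hydride gives the allylic alcohol without touching the alkene geometry or the silyl alkyne.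

Step 4
Reactants: 6 (2E)-3-isopropyl-7-(trimethylsilyl)hept-2-en-6-yn-1-ol
Product: 7 {(2R,3R)-3-isopropyl-3-[4-(trimethylsilyl)but-3-yn-1-yl]oxiran-2-yl}methanol
Conditions: Ti(OiPr)4 (10 mol %), D-(−)-diethyl tartrate (12 mol %), t-BuOOH, 4 Å MS, CH2Cl2, −20 °C
Reagents that add atoms: tert-butyl hydroperoxide, CC(C)(C)OO
Why: Katsuki–Sharpless asymmetric epoxidation: the titanium tartrate delivers oxygen to one face of the hydroxyl-bearing alkene, and the D-(−)-tartrate should give the 2R,3R epoxide (the sense known for geraniol with this ligand), which fixes C4 of the target; the substrate has the favourable pattern of a primary chain cis and the branched group trans to CH2OH.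

Step 5
Reactants: 7 {(2R,3R)-3-isopropyl-3-[4-(trimethylsilyl)but-3-yn-1-yl]oxiran-2-yl}methanol
Product: 9 (3S)-3-isopropylhept-6-yne-1,3-diol, via silyl alkyne diol 8 (not isolated)
Conditions: NaAlH2(OCH2CH2OMe)2, THF, 0 °C; then MeOH, K2CO3, rt
Reagents that add atoms: none
Why: The aluminate at O1 delivers hydride to C2, the less substituted epoxide carbon, so the 1,3-diol forms with the tertiary C–O bond untouched (configuration retained), and methanolic carbonate then cleaves the alkynyl C–Si bond.

Step 6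
Reactants: 9 (3S)-3-isopropylhept-6-yne-1,3-diol
Product: 10 (3S)-3-hydroxy-3-isopropylhept-6-ynoic acid
Conditions: TEMPO (20 mol %), PhI(OAc)2 (2.2 equiv), MeCN/H2O 1:1, rt
Reagents that add atoms: water, O
Why: Oxoammonium (TEMPO) oxidation takes the primary alcohol through the aldehyde hydrate to the acid and leaves the tertiary alcohol and the alkyne alone.

Step 7
Reactants: 10 (3S)-3-hydroxy-3-isopropylhept-6-ynoic acid
Product: 11 (3S)-3-hydroxy-3-isopropyl-N-methoxy-N-methylhept-6-ynamide
Conditions: MeNH(OMe)·HCl, EDC·HCl, HOBt (cat.), iPr2NEt, CH2Cl2, 0 °C to rt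
Reagents that add atoms: N,O-dimethylhydroxylamine hydrochloride, CNOC.Cl
Why: Carbodiimide amide coupling; the hindered tertiary β-hydroxyl does not compete with the amine.

Step 8
Reactants: 11 (3S)-3-hydroxy-3-isopropyl-N-methoxy-N-methylhept-6-ynamide
Product: 12 (3S)-3-isopropyl-N-methoxy-N-methyl-3-(triethylsilyloxy)hept-6-ynamide
Conditions: Et3SiOTf, 2,6-lutidine, CH2Cl2, 0 °C
Reagents that add atoms: triethylsilyl trifluoromethanesulfonate, CC[Si](CC)(CC)OS(=O)(=O)C(F)(F)F
Why: Silyl triflate silylation of the tertiary alcohol, which must be masked against retro-aldol cleavage once C6 is a ketone; at the carbinol centre the siloxy group is smaller than isopropyl, which the key step uses.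

Step 9
Reactants: 12 (3S)-3-isopropyl-N-methoxy-N-methyl-3-(triethylsilyloxy)hept-6-ynamide
Product: 14 (3S,6E)-3-isopropyl-N-methoxy-N,6-dimethyl-8-oxo-3-(triethylsilyloxy)dec-6-enamide, via alkenylalane 13 (not isolated)
Conditions: Me3Al, Cp2ZrCl2 (20 mol %), CH2Cl2, 0 °C to rt; then EtCOCl, Pd(PPh3)4 (5 mol %), ZnCl2 (20 mol %), THF, 0 °C to rt
Reagents that add atoms: trimethylaluminium, C[Al](C)C; propanoyl chloride, CCC(=O)Cl
Why: Zirconium-catalysed carboalumination (Negishi) adds methyl and aluminium syn across the terminal alkyne with aluminium on the terminal carbon, and palladium-catalysed acylation of the alkenyl metal with retention should give the E enone, a geometry that ketone olefination or cross-metathesis would not secure.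

Step 10
Reactants: 14 (3S,6E)-3-isopropyl-N-methoxy-N,6-dimethyl-8-oxo-3-(triethylsilyloxy)dec-6-enamide
Product: 15 (3S,6E,8Z)-8-(tert-butyldimethylsilyloxy)-3-isopropyl-N-methoxy-N,6-dimethyl-3-(triethylsilyloxy)deca-6,8-dienamide
Conditions: t-BuMe2SiOTf, Et3N, CH2Cl2, −78 to 0 °C
Reagents that add atoms: tert-butyldimethylsilyl trifluoromethanesulfonate, CC(C)(C)[Si](C)(C)OS(=O)(=O)C(F)(F)F
Why: Soft enolisation of the ethyl ketone at its CH2 group gives the cross-conjugated Z silyl dienol ether; the Weinreb amide is not enolised, which is why the ketone at C6 is still masked as the amide here.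

Step 11
Reactants: 15 (3S,6E,8Z)-8-(tert-butyldimethylsilyloxy)-3-isopropyl-N-methoxy-N,6-dimethyl-3-(triethylsilyloxy)deca-6,8-dienamide
Product: 16 (4S,7E,9Z)-9-(tert-butyldimethylsilyloxy)-1-chloro-4-isopropyl-7-methyl-4-(triethylsilyloxy)undeca-7,9-dien-2-one
Conditions: ICH2Cl, MeLi·LiBr, THF, −78 °C; aq. NH4Cl
Reagents that add atoms: chloroiodomethane, ClCI
Why: Chloromethyllithium from iodine–lithium exchange adds once to the Weinreb amide (the chelated adduct collapses only on quench), so the acidic α-chloro ketone is made last and never meets silylating or enolising reagents; both silyl ethers are inert to the carbenoid at −78 °C.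

Step 12
Reactants: 16 (4S,7E,9Z)-9-(tert-butyldimethylsilyloxy)-1-chloro-4-isopropyl-7-methyl-4-(triethylsilyloxy)undeca-7,9-dien-2-one
Product: 18 (3R,3aR,6R,8aR)-7-(tert-butyldimethylsilyloxy)-3-isopropyl-6,8a-dimethyl-3-(triethylsilyloxy)-2,3,3a,5,6,8a-hexahydroazulen-4(1H)-one (trans-fused cycloadduct), via oxyallyl cation 17 (not isolated)
Conditions: Et3N, LiClO4 (3 M), Et2O, rt; then DBU (0.2 equiv), rt
Reagents that add atoms: none
Why: Et3N removes a C5 proton of 16 and lithium perchlorate assists loss of chloride from C7, giving the 2-oxidoallyl cation 17, which adds across the termini C1 and C8 of the tethered 2-siloxydiene; the closest known reaction type is the intramolecular oxyallyl (4+3) cycloaddition of α-halo ketones with tethered dienes (Föhlisch conditions). The cyclopentane closes through C1–C5 (five-ring attack on C1 along the three-atom tether C2–C4) and the cycloheptenone through C7–C8, concerted or closely stepwise, with the silyl enol ether reappearing at C9=C10. C1 is the centre that counts: the tether should fold so that the oxyallyl carbons lie away from the C4 isopropyl group and next to the smaller siloxy group, which puts C5–C6 trans to isopropyl and, with the E diene and a trans ring fusion, the C1 methyl cis to the C4 oxygen. C5 lies next to the new ketone and is held in the more stable trans-fused arrangement by DBU, while C8 (methyl trans to the C1 methyl from suprafacial addition to the Z enol ether) is erased later. The step needs seven-ring closure through C8 in preference to five-ring (3+2) closure through C10, and ionisation in preference to Favorskii rearrangement or E1cB loss of the siloxy group; the aprotic, weakly basic medium and the poor leaving-group ability of the tertiary siloxide are meant to secure this.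

Step 13
Reactants: 18 trans-fused cycloadduct
Product: 19 6α-alcohol (1β-Me 4α-iPr 4β-OTES 5α-H 6α-OH 8α-Me 9-OTBS Δ9(10))
Conditions: Li, NH3 (l), THF, t-BuOH, −78 °C; NH4Cl
Reagents that add atoms: none
Why: Dissolving-metal reduction should give the thermodynamically preferred equatorial (α) alcohol, trans to the C4 oxygen, whereas hydride reagents would be steered to the α face by the syn-axial C1 methyl and the C4 siloxy group and give the axial epimer; the silyl enol ether and the silyl ether are inert.

Step 14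
Reactants: 19 6α-alcohol; 20 4-(tert-butyldimethylsilyloxy)benzoic acid
Product: 22 6α-aroyloxy 9-ketone (1β-Me 4α-iPr 4β-OTES 5α-H 6α-OCOAr 8α-Me 9-oxo; Ar = 4-TBSO-phenyl), via ester enol ether 21 (not isolated)
Conditions: 20, DCC, DMAP, CH2Cl2, rt; then 0.5 M HCl, THF, 0 °C
Reagents that add atoms: none
Why: Steglich esterification of the only free hydroxyl, then acid hydrolysis of the silyl enol ether by protonation at C10, which is much faster than cleavage of the tertiary silyl ether or the aryl silyl ether; acylation before hydrolysis avoids a transannular hemiketal between O6 and C9.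

Step 15
Reactants: 22 6α-aroyloxy 9-ketone
Product: 23 Δ8(9) enol triflate (9-triflyloxy; otherwise as 22)
Conditions: Tf2O, 2,6-di-tert-butyl-4-methylpyridine, CH2Cl2, 0 °C to rt
Reagents that add atoms: trifluoromethanesulfonic anhydride, O=S(=O)(OS(=O)(=O)C(F)(F)F)C(F)(F)F
Why: Enol triflate formation with triflic anhydride and a hindered pyridine (Stang conditions) favours the more substituted C8=C9 isomer, C10 being shielded by the quaternary C1; the C8 stereocentre is removed here.

Step 16
Reactants: 23 Δ8(9) enol triflate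
Product: 24 Δ8(9) alkene (1β-Me 4α-iPr 4β-OTES 5α-H 6α-OCOAr 8-Me)
Conditions: Pd(OAc)2 (5 mol %), PPh3, Bu3N, HCO2H, DMF, 60 °C
Reagents that add atoms: none
Why: Palladium-catalysed formate reduction of the vinyl triflate (oxidative addition, hydride transfer from formate, reductive elimination) replaces OTf by H without moving the double bond.

Step 17
Reactants: 24 Δ8(9) alkene
Product: 26 8β,9α-diol (1β-Me 4α-iPr 4β-OTES 5α-H 6α-OCOAr 8α-Me 8β-OH 9α-OH), via epoxide 25 (not isolated)
Conditions: mCPBA, NaHCO3, CH2Cl2, 0 °C; then HClO4 (cat.), THF/H2O, 0 °C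
Reagents that add atoms: 3-chloroperoxybenzoic acid, OOC(=O)c1cccc(Cl)c1; water, O
Why: Prilezhaev epoxidation should occur on the α face, away from the axial C1 methyl that is syn-axial to C9 on the β face, and acid-catalysed hydrolysis opens the epoxide at tertiary C8 with inversion, which gives the 8β,9α trans diol in one sense only; O4 stays silylated so that it cannot add to the activated epoxide.

Step 18
Reactants: 26 8β,9α-diol
Product: 27 target, 6α-(4-hydroxybenzoyloxy)-4β,8β,9α-triol
Conditions: HF·pyridine, pyridine/THF, 0 °C to rt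
Reagents that add atoms: none
Why: Fluoride-driven cleavage of the tertiary triethylsilyl ether and the aryl silyl ether; ester, diol and all stereocentres are untouched.

Compound list
1 | ethyl 4-methyl-3-oxopentanoate | CCOC(=O)CC(=O)C(C)C | starting material
2 | ethyl (2Z)-4-methyl-3-[(trifluoromethylsulfonyl)oxy]pent-2-enoate | CCOC(=O)/C=C(\OS(=O)(=O)C(F)(F)F)C(C)C | intermediate
3 | (4-bromobut-1-yn-1-yl)trimethylsilane | C[Si](C)(C)C#CCCBr | starting material
4 | [4-(trimethylsilyl)but-3-yn-1-yl]magnesium bromide | C[Si](C)(C)C#CCC[Mg]Br | intermediate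
5 | ethyl (2E)-3-isopropyl-7-(trimethylsilyl)hept-2-en-6-ynoate | CCOC(=O)/C=C(/C(C)C)CCC#C[Si](C)(C)C | intermediate
6 | (2E)-3-isopropyl-7-(trimethylsilyl)hept-2-en-6-yn-1-ol | OC/C=C(/C(C)C)CCC#C[Si](C)(C)C | intermediate
7 | {(2R,3R)-3-isopropyl-3-[4-(trimethylsilyl)but-3-yn-1-yl]oxiran-2-yl}methanol | OC[C@H]1O[C@@]1(C(C)C)CCC#C[Si](C)(C)C | intermediate
8 | (3S)-3-isopropyl-7-(trimethylsilyl)hept-6-yne-1,3-diol | OCC[C@](O)(C(C)C)CCC#C[Si](C)(C)C | intermediate
9 | (3S)-3-isopropylhept-6-yne-1,3-diol | OCC[C@](O)(C(C)C)CCC#C | intermediate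
10 | (3S)-3-hydroxy-3-isopropylhept-6-ynoic acid | OC(=O)C[C@](O)(C(C)C)CCC#C | intermediate
11 | (3S)-3-hydroxy-3-isopropyl-N-methoxy-N-methylhept-6-ynamide | CON(C)C(=O)C[C@](O)(C(C)C)CCC#C | intermediate
12 | (3S)-3-isopropyl-N-methoxy-N-methyl-3-(triethylsilyloxy)hept-6-ynamide | CON(C)C(=O)C[C@](O[Si](CC)(CC)CC)(C(C)C)CCC#C | intermediate
13 | dimethyl alkenylalane from syn methylalumination of 12 (E, aluminium on the terminal carbon) | CON(C)C(=O)C[C@](O[Si](CC)(CC)CC)(C(C)C)CC/C(C)=C/[Al](C)C | intermediate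
14 | (3S,6E)-3-isopropyl-N-methoxy-N,6-dimethyl-8-oxo-3-(triethylsilyloxy)dec-6-enamide | CON(C)C(=O)C[C@](O[Si](CC)(CC)CC)(C(C)C)CC/C(C)=C/C(=O)CC | intermediate
15 | (3S,6E,8Z)-8-(tert-butyldimethylsilyloxy)-3-isopropyl-N-methoxy-N,6-dimethyl-3-(triethylsilyloxy)deca-6,8-dienamide | CON(C)C(=O)C[C@](O[Si](CC)(CC)CC)(C(C)C)CC/C(C)=C/C(O[Si](C)(C)C(C)(C)C)=C/C | intermediate
16 | (4S,7E,9Z)-9-(tert-butyldimethylsilyloxy)-1-chloro-4-isopropyl-7-methyl-4-(triethylsilyloxy)undeca-7,9-dien-2-one | ClCC(=O)C[C@](O[Si](CC)(CC)CC)(C(C)C)CC/C(C)=C/C(O[Si](C)(C)C(C)(C)C)=C/C | intermediate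
17 | oxyallyl cation (2-oxidoallyl zwitterion) formed from 16 by loss of HCl | [CH2+]C([O-])=C[C@](O[Si](CC)(CC)CC)(C(C)C)CC/C(C)=C/C(O[Si](C)(C)C(C)(C)C)=C/C | intermediate
18 | (3R,3aR,6R,8aR)-7-(tert-butyldimethylsilyloxy)-3-isopropyl-6,8a-dimethyl-3-(triethylsilyloxy)-2,3,3a,5,6,8a-hexahydroazulen-4(1H)-one; core: 1β-Me, 4α-iPr, 4β-OTES, 5α-H, 6-oxo, 8α-Me, 9-OTBS, Δ9(10) | CC(C)[C@]1(O[Si](CC)(CC)CC)CC[C@]2(C)C=C(O[Si](C)(C)C(C)(C)C)[C@H](C)CC(=O)[C@H]21 | intermediate
19 | 6α-alcohol; core: 1β-Me, 4α-iPr, 4β-OTES, 5α-H, 6α-OH, 8α-Me, 9-OTBS, Δ9(10) | CC(C)[C@]1(O[Si](CC)(CC)CC)CC[C@]2(C)C=C(O[Si](C)(C)C(C)(C)C)[C@H](C)C[C@H](O)[C@H]21 | intermediate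
20 | 4-(tert-butyldimethylsilyloxy)benzoic acid | OC(=O)c1ccc(O[Si](C)(C)C(C)(C)C)cc1 | starting material
21 | 6α-[4-(tert-butyldimethylsilyloxy)benzoate] of 19, silyl enol ether intact | CC(C)[C@]1(O[Si](CC)(CC)CC)CC[C@]2(C)C=C(O[Si](C)(C)C(C)(C)C)[C@H](C)C[C@H](OC(=O)c3ccc(O[Si](C)(C)C(C)(C)C)cc3)[C@H]21 | intermediate
22 | 9-ketone; core: 1β-Me, 4α-iPr, 4β-OTES, 5α-H, 6α-[4-(TBSO)benzoyloxy], 8α-Me, 9-oxo | CC(C)[C@]1(O[Si](CC)(CC)CC)CC[C@]2(C)CC(=O)[C@H](C)C[C@H](OC(=O)c3ccc(O[Si](C)(C)C(C)(C)C)cc3)[C@H]21 | intermediate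
23 | enol triflate; core: as 22 with 9-OTf and Δ8(9) | CC(C)[C@]1(O[Si](CC)(CC)CC)CC[C@]2(C)CC(OS(=O)(=O)C(F)(F)F)=C(C)C[C@H](OC(=O)c3ccc(O[Si](C)(C)C(C)(C)C)cc3)[C@H]21 | intermediate
24 | alkene; core: 1β-Me, 4α-iPr, 4β-OTES, 5α-H, 6α-[4-(TBSO)benzoyloxy], 8-Me, Δ8(9) | CC(C)[C@]1(O[Si](CC)(CC)CC)CC[C@]2(C)CC=C(C)C[C@H](OC(=O)c3ccc(O[Si](C)(C)C(C)(C)C)cc3)[C@H]21 | intermediate
25 | 8α,9α-epoxide of 24 (8β-Me) | CC(C)[C@]1(O[Si](CC)(CC)CC)CC[C@]2(C)C[C@@H]3O[C@]3(C)C[C@H](OC(=O)c4ccc(O[Si](C)(C)C(C)(C)C)cc4)[C@H]21 | intermediate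
26 | 8β,9α-diol; core: 1β-Me, 4α-iPr, 4β-OTES, 5α-H, 6α-[4-(TBSO)benzoyloxy], 8α-Me, 8β-OH, 9α-OH | CC(C)[C@]1(O[Si](CC)(CC)CC)CC[C@]2(C)C[C@H](O)[C@@](C)(O)C[C@H](OC(=O)c3ccc(O[Si](C)(C)C(C)(C)C)cc3)[C@H]21 | intermediate
27 | CNP0197754.1; core: 1β-Me, 4α-iPr, 4β-OH, 5α-H, 6α-(4-hydroxybenzoyloxy), 8α-Me, 8β-OH, 9α-OH (1R,4R,5S,6S,8S,9S in core numbering) | CC(C)[C@]1(O)CC[C@]2(C)C[C@H](O)[C@@](C)(O)C[C@H](OC(=O)c3ccc(O)cc3)[C@H]21 | target

Total step count: 18. Longest linear sequence: 18 steps (1 to 27); 3 and 20 enter directly.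

Steps most likely to fail

Step 12. The cation may be consumed by Favorskii rearrangement or by E1cB expulsion of the C4 siloxide under the basic conditions. It may also close the five-membered ring through C10 instead of the seven-membered ring through C8, or add to the wrong face at C1. The fallback generates the oxyallyl species reductively and without base (Noyori–Hoffmann type). It sets out from 15: deprotonation next to the amide (LiN(iPr)2, THF, −78 °C) and chlorination with C2Cl6 would give the 2-chloro amide F1. Chloromethyllithium, as in step 11, would convert it into the 1,3-dichloro ketone F2. Zinc–copper couple with NaI in MeCN would then remove both halides and release the zinc oxyallyl species, which cyclises as in step 12. The route is rejoined at 18.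

Step 17. The peracid may attack the β face of the C8=C9 bond, or the epoxide may rearrange under acid (allylic alcohol, ketone) instead of being hydrated.

Step 15. Enolisation may lose its regiocontrol and give the C9=C10 triflate. The fallback makes the alkene by reduction and syn elimination. It sets out from 22: LiBH(s-Bu)3 in THF at −78 °C, attacking the less hindered α face, would give the 9β-alcohol F3. The Burgess reagent in toluene at 60 °C would eliminate it through the cis C8 hydrogen. The route is rejoined at 24.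

Further compounds
F1 | step 12 | (3R,6E,8Z)-8-(tert-butyldimethylsilyloxy)-2-chloro-3-isopropyl-N-methoxy-N,6-dimethyl-3-(triethylsilyloxy)deca-6,8-dienamide (C2 epimers) | CON(C)C(=O)C(Cl)[C@](O[Si](CC)(CC)CC)(C(C)C)CC/C(C)=C/C(O[Si](C)(C)C(C)(C)C)=C/C
F2 | step 12 | (4R,7E,9Z)-9-(tert-butyldimethylsilyloxy)-1,3-dichloro-4-isopropyl-7-methyl-4-(triethylsilyloxy)undeca-7,9-dien-2-one (C3 epimers) | ClCC(=O)C(Cl)[C@](O[Si](CC)(CC)CC)(C(C)C)CC/C(C)=C/C(O[Si](C)(C)C(C)(C)C)=C/C
F3 | step 15 | 9β-alcohol of 22 (8α-Me, 8β-H) | CC(C)[C@]1(O[Si](CC)(CC)CC)CC[C@]2(C)C[C@@H](O)[C@H](C)C[C@H](OC(=O)c3ccc(O[Si](C)(C)C(C)(C)C)cc3)[C@H]21
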